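The runs are simulated with constants of no real substance; the scatter is artificial.

- The product to watch is left-handed product: where its plateau stands tells us how much left-handed substrate has gone, and the excess follows from that.

the same everywhere: left-handed substrate 0.050 M; right-handed substrate 0.050 M
- winter: partner 0.055 M; protic impurity 0.063 M; run made earlier
- summer: partner 0.055 M; protic impurity 0.17 M; run made earlier
- maple: partner 0.0550 M; protic impurity 0.0500 M; time 3.0 h
- elm: partner 0.0550 M; protic impurity 0.150 M; time 3.0 h

| run | time / h | left-handed product / % | right-handed product / % |
|---|---|---|---|
| winter | 0.250 | 26 | 1 |
| winter | 0.500 | 32 | 2 |
| winter | 1.33 | 42 | 0 |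
| winter | 3.00 | 42 | 4 |
| summer | 0.250 | 28 | 2 |
| summer | 0.500 | 34 | 4 |
| summer | 1.33 | 37 | 5 |
| summer | 3.00 | 39 | 1 |

(each reading ± 1.5 percentage points)

* the winner by excess of left-handed product over right-handed product in the product; "neither" if no more than 2 percentage points parts them (maple / elm / neither)
* excess of left-handed product over right-handed product in the product at the end, maple
* excess of left-handed product over right-handed product in the product at the end, elm

- partner is single-handed; left-handed substrate and right-handed substrate are mirror images of each other, charged as a racemate, each of them at the stated concentration
- what was read earlier has a scatter of 1.5 percentage points, one standard deviation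
- an excess is below zero if the other one leads
- the handed part of partner does not stay in what it makes, so the products of the two hands are mirror images too

- Winter and summer look nearly the same, and both flatten by 1.33 h. Over the last two readings, left-handed product averages 42.0% in winter and 38.0% in summer, below the 50.0% that left-handed substrate can give.
- Pooling those four readings gives 40.0% left-handed product and 2.50% right-handed product.
- Partner went in at 1.10 equivalents to left-handed substrate, yet the left-handed product readings level off short of what that substrate can give, so we read partner as the limiting reagent. From these readings we reckon that winter lost 0.0105 M of partner to something other than product, and summer lost 0.0145 M, with impurity at 0.17 M against 0.063 M.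
- Both substrates meet the same partner, so we carry one number: the selectivity factor s, the logarithm of the fraction of left-handed substrate left over the logarithm of the fraction of right-handed substrate left. The pooled readings give s = 31.4, a rough value: each reading scatters by 1.5 percentage points.
- Given s, the plateau gives the excess. Maple at winter's plateau gets 87.3%, and elm at summer's gets 88.9%. In our reckoning elm is higher by 1.6 points, inside the 2 points margin, so we say neither.
- The forecast also says neither, with 89% for maple and 87% for elm, in its words “I shrink the gap strongly and call it neither”; it ranks maple higher, where we rank elm higher.
- The flasks give neither: maple 85.1%, elm 86.0%.

    partner + left-handed substrate → left-handed product (k = 96.5 M⁻¹ h⁻¹)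
    partner + right-handed substrate → right-handed product (k = 3.67 M⁻¹ h⁻¹)
    partner → decomposed reagent (k = 0.110 h⁻¹)
    partner + protic impurity → quenched reagent (k = 1.93 M⁻¹ h⁻¹)
    2 partner → homo dimer (k = 6.56 M⁻¹ h⁻¹)

- In elm at the end, partner stands at 0.30% of its charge and left-handed substrate at 19% of its charge; with s, that left-handed substrate gives an excess of 88.0%. A neighbour of elm charged with 0.14 M of partner ends with left-handed substrate down to 0.082% of its charge, where s gives 66.3%, and the excess in that flask ends at 61.7%.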